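Slowness is the first thing to read in the east run, which is this flask followed so far: E's fall keeps losing speed.

- east: E 1.4 M; X 1.82 M; G 1.4 M; the very flask that is asked about, followed so far
- flask: E 1.4 M; X 1.82 M; G 1.40 M; time 50 min
east run (percent of the E charged)

| time / min | J / % | E / % |
|---|---|---|
| 2.50 | 2.6 | 65.4 |
| 8.00 | 8.9 | 36.8 |
| 15.0 | 11.6 | 23.2 |
| 20.0 | 12.5 | 19.5 |
| 30.0 | 11.4 | 14.7 |
| 40.0 | 10.6 | 12.8 |

(each reading ± 0.3 percentage points)
- what is taken out of J is counted as made
- additions bring no volume worth counting
- ash: change nothing and wait 1.5 h more
- elm: at 50 min take out 90% of the J then present, then wait 1.5 h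
- larch: at 50 min add E, 50.0% of the amount charged, then wait 1.5 h
- J, in percent of the E first charged, at 50 min
- what to do for the largest gain in J; "none" if nothing gains more than 2 percentage points (ash / elm / larch / none)
- J present, with what was taken out counted in, in percent of the E first charged, after ash
- J present, with what was taken out counted in, in percent of the E first charged, after elm

Take λ, the logarithm of E's drop divided by the time it took. If E's step is one-way and pseudo-first-order, λ is proportional to X. Over the first reading λ is 0.170 min⁻¹, and between 30.0 min and 40.0 min it is 0.0138 min⁻¹, so X stands near 8.15% of its early level.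

Call b = 1.30 the X budget, the moles of X charged per mole of E charged. J costs two X, and b is less than two, so X is the limiting reagent. Each E that has reacted costs one X, and each second exchange one more. The twice-exchanged share D is therefore b times the fraction of X spent, minus the fraction of E spent. That gives D = 33.2% between those two readings, while J reads about 11.0%. J thus holds about a third of D, and the rest sits in a form you do not see.

Suppose J at 50 min stands near its last reading and that form refills J in the same proportion: then I estimate that elm takes 9.54% and the total comes to 17.4%, with D held as it stood. Larch lowers b to 0.867, so I expect no gain from it. The weak link is the early X level, which had already dropped during the first reading. Correcting for that gives D = 34.6% and a total of 17.5%.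

The forecast takes another route, with reversible steps: “The slow first step uses up X and builds G, dragging J down”. It gives 10.6% now, 10.3% after ash, 17.1% after elm, and chooses elm.

The flask gives 10.6% now, 10.2% after ash and 17.3% after elm, so elm gains 6.7 percentage points.

    E + X → G + Z (k = 0.110 M⁻¹ min⁻¹)
    Z + X → G + J (k = 0.0430 M⁻¹ min⁻¹)
    J ⇌ L (K = 2.90, k = 0.110 min⁻¹)

J and L relax with a half-life of 4.69 min, short against 50 min. With 3.5% of X and 11% of E left at 50.0 min, b gives D = 36.9% in this flask, where J is 10.6% and L 26.4%. A neighbour flask, charged with 2.4 M of E, has b = 0.758; at 50 min it keeps 0.033% of its X and 37% of its E, so D = 12.6%, with J at 3.27% and L at 9.30%.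

(The readings were generated by integration for substances that don't exist.)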